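The octane chain is cut between C4 (the CH2 between the two carbinol carbons) and C5 (the acetoxy carbon bearing propyl). The key step is a nickel-hydride hydroalkylation. An E/Z mixture of but-1-enyl acetate is hydrometallated at C5. The resulting chelated α-acetoxyalkyl-nickel couples with the C4 radical from an enantiopure β-acetoxy iodide that carries C1–C4 and the guaiacyl ring. One operation thus forms C4–C5, sets C5 under ligand control, funnels both alkene isomers into one configuration and delivers C5 already as its acetate. The feature exploited is the C5 acetoxy group, whose carbonyl oxygen directs nickel; the benzene ring stays a spectator. C3 comes from (S)-epichlorohydrin.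

Key step: step 4

Numbering used: C1 is the benzylic CH2, C3 and C5 carry the acetates, C8 is the chain methyl; the target is the syn-(3S,5R) diacetate.
Assumption: the sense of induction of the bis(oxazoline) ligand on 9 is not predicted here. Both ligand antipodes are accessible, and the one that gives (5R), that is the syn diastereomer of 10, is used.
Assumption: benzyl chloride 1 is taken as a catalogue compound.

Step 1
Reactants: 1 4-(benzyloxy)-3-methoxybenzyl chloride; 2 (S)-epichlorohydrin
Product: 5 (S)-2-{2-[4-(benzyloxy)-3-methoxyphenyl]ethyl}oxirane, via benzylic Grignard reagent 3 (not isolated), via chlorohydrin 4 (not isolated)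
Conditions: Mg, THF, 0 °C (slow addition of 1); CuI (10 mol %), 2, −30 °C; 1 M HCl quench; crude 4, aq. NaOH, THF, rt
Reagents that add atoms: none
Why: Copper-catalysed Grignard opening of the epoxide of 2 at its unsubstituted carbon and base-induced intramolecular Williamson closure of chlorohydrin 4 never touch the C–O bond of the stereocentre, so the (S) centre of 2 is carried unchanged into 5 as the future C3.

Step 2
Reactants: 5 (S)-2-{2-[4-(benzyloxy)-3-methoxyphenyl]ethyl}oxirane
Product: 7 (S)-4-[4-(benzyloxy)-3-methoxyphenyl]-1-iodobutan-2-yl acetate, via iodohydrin 6 (not isolated)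
Conditions: LiI, AcOH, THF, rt; then Ac2O, pyridine, DMAP (cat.), 0 °C to rt
Reagents that add atoms: lithium iodide [Li+].[I-]; acetic anhydride CC(=O)OC(C)=O
Why: Halohydrin formation by SN2 attack of iodide on the acid-activated terminal epoxide at its unhindered CH2, followed by DMAP-catalysed acetylation, leaves the C3–O bond intact, so C3 stays (S).

Step 3
Reactants: 8 butanal
Product: 9 but-1-en-1-yl acetate (E/Z mixture)
Conditions: Ac2O, KOAc (cat.), reflux; distillation
Reagents that add atoms: acetic anhydride CC(=O)OC(C)=O
Why: Enol acetylation of an enolisable aldehyde (Ac2O/KOAc) gives the enol ester as an E/Z mixture, which needs no separation because step 4 erases the alkene geometry.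

Step 4
Reactants: 7 (S)-4-[4-(benzyloxy)-3-methoxyphenyl]-1-iodobutan-2-yl acetate; 9 but-1-en-1-yl acetate (E/Z mixture, 2.5 equiv)
Product: 10 (3S,5R)-1-[4-(benzyloxy)-3-methoxyphenyl]octane-3,5-diyl diacetate
Conditions: NiBr2·glyme (10 mol %), chiral bis(oxazoline) ligand (12 mol %), (EtO)2MeSiH, KF, DMA/t-BuOH, 0–10 °C
Reagents that add atoms: none
Why: A ligated nickel hydride, formed from the nickel salt, the silane and fluoride, inserts into the C=C bond of 9 with H going to C6 and Ni to C5, because the acetate C=O then closes a five-membered chelate on nickel; low-valent nickel abstracts iodine from 7, the primary C4 radical is captured by the chelated α-acetoxybutyl-nickel, and reductive elimination from Ni(III) forms C4–C5. The closest known reaction type is the NiH-catalysed regio- and enantioselective hydroalkylation of enol esters and enamides with unactivated alkyl iodides, a relative of the enantioconvergent nickel coupling of racemic 1-bromoalkyl esters. No ring is closed. The only new stereocentre, C5, is controlled by the C2-symmetric bis(oxazoline) ligand and not by the remote C3 centre, and the E and Z isomers of 9 should both be funnelled into (R)-C5 because C6 becomes a CH2 group and only the nickel-bearing face of C5 counts. The step needs α-regioselectivity (secured by the chelating acetate), cross- over homo-coupling (secured by the separate radical and organonickel roles and by the excess of cheap 9), and survival of the β-acetoxy group of 7 (C4 enters as a free radical that does not expel acetate, and the Ni(III) dialkyl should eliminate reductively faster than it loses acetate). Because C3 is already enantiopure, any leakage at C5 should appear as the (3S,5S) diastereomer, removable by chromatography, so 10 should emerge as a single enantiomer.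

Step 5
Reactants: 10 (3S,5R)-1-[4-(benzyloxy)-3-methoxyphenyl]octane-3,5-diyl diacetate
Product: 11 (3S,5R)-1-(4-hydroxy-3-methoxyphenyl)octane-3,5-diyl diacetate (target)
Conditions: H2 (1 atm), Pd/C, EtOAc, rt
Reagents that add atoms: none
Why: Catalytic hydrogenolysis cleaves only the benzylic C–O bond of the aryl benzyl ether, while the two secondary acetates, the methyl ether and both stereocentres are inert.

Compound list
1 | 4-(benzyloxy)-3-methoxybenzyl chloride | COc1cc(CCl)ccc1OCc1ccccc1 | starting material
2 | (S)-epichlorohydrin | ClC[C@@H]1CO1 | starting material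
3 | [4-(benzyloxy)-3-methoxybenzyl]magnesium chloride | COc1cc(C[Mg]Cl)ccc1OCc1ccccc1 | intermediate
4 | (S)-4-[4-(benzyloxy)-3-methoxyphenyl]-1-chlorobutan-2-ol | ClC[C@H](CCc1ccc(OCc2ccccc2)c(OC)c1)O | intermediate
5 | (S)-2-{2-[4-(benzyloxy)-3-methoxyphenyl]ethyl}oxirane | C1[C@H](CCc2ccc(OCc3ccccc3)c(OC)c2)O1 | intermediate
6 | (S)-4-[4-(benzyloxy)-3-methoxyphenyl]-1-iodobutan-2-ol | IC[C@H](CCc1ccc(OCc2ccccc2)c(OC)c1)O | intermediate
7 | (S)-4-[4-(benzyloxy)-3-methoxyphenyl]-1-iodobutan-2-yl acetate | IC[C@H](CCc1ccc(OCc2ccccc2)c(OC)c1)OC(C)=O | intermediate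
8 | butanal | CCCC=O | starting material
9 | but-1-en-1-yl acetate (E/Z mixture) | CCC=COC(C)=O | intermediate
10 | (3S,5R)-1-[4-(benzyloxy)-3-methoxyphenyl]octane-3,5-diyl diacetate | CCC[C@H](C[C@H](CCc1ccc(OCc2ccccc2)c(OC)c1)OC(C)=O)OC(C)=O | intermediate
11 | (3S,5R)-1-(4-hydroxy-3-methoxyphenyl)octane-3,5-diyl diacetate | CCC[C@H](C[C@H](CCc1ccc(O)c(OC)c1)OC(C)=O)OC(C)=O | target

Total step count: 5. Longest linear sequence: 4 (steps 1, 2, 4, 5).

Steps most likely to fail

Step 4. The C4 fragment may lose its acetate by β-elimination at nickel, the C–I bond may be reduced prematurely by the hydride, or facial control at C5 may be incomplete. The fallback sets out from 5 and 8 and comes back at 10. Butanal 8 is thioacetalised with propane-1,3-dithiol (BF3·OEt2) to 2-propyl-1,3-dithiane F1, which n-BuLi (THF, −30 °C) converts into 2-lithio-2-propyl-1,3-dithiane F2. This acyl-anion equivalent opens epoxide 5 at its CH2 terminus, forming the same C4–C5 bond, to give the hydroxy dithiane F3. MeI/CaCO3 in aqueous MeCN unmasks the (S)-β-hydroxy ketone F4. Narasaka–Prasad reduction (Et2BOMe, NaBH4, THF/MeOH, −78 °C) delivers hydride within the boron chelate to give the syn-(3S,5R)-diol F5, and Ac2O/pyridine converts it into 10.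

Step 1. Wurtz-type homocoupling may occur during formation of the electron-rich benzylic Grignard reagent, and attack at the chloromethyl carbon of 2 may compete. The fallback sets out from 1 and comes back at 5. Allylmagnesium chloride alkylates benzylic chloride 1, so the polarity is reversed and no benzylic organometallic is needed; this gives 1-(benzyloxy)-4-(but-3-enyl)-2-methoxybenzene F6. mCPBA gives the racemic epoxide F7. Hydrolytic kinetic resolution with (S,S)-(salen)Co(III)OAc and about half an equivalent of water should hydrolyse the (R)-epoxide to the (R)-diol F8 and leave 5.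

Step 2. The iodohydrin may re-close to the epoxide during the basic acetylation, or iodide may attack at the internal carbon. The fallback sets out from 4 (isolated after the acidic quench of step 1 instead of being closed) and comes back at 7. Ac2O/pyridine gives the chloro acetate F9. A Finkelstein exchange (NaI, butan-2-one, reflux) then replaces chloride by iodide without a free alkoxide or an epoxide being involved.

Further compounds
F1 | step 4 | 2-propyl-1,3-dithiane | CCCC1SCCCS1
F2 | step 4 | 2-lithio-2-propyl-1,3-dithiane | [Li]C1(CCC)SCCCS1
F3 | step 4 | (S)-4-[4-(benzyloxy)-3-methoxyphenyl]-1-(2-propyl-1,3-dithian-2-yl)butan-2-ol | CCCC1(C[C@H](CCc2ccc(OCc3ccccc3)c(OC)c2)O)SCCCS1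
F4 | step 4 | (S)-1-[4-(benzyloxy)-3-methoxyphenyl]-3-hydroxyoctan-5-one | CCCC(=O)C[C@H](CCc1ccc(OCc2ccccc2)c(OC)c1)O
F5 | step 4 | (3S,5R)-1-[4-(benzyloxy)-3-methoxyphenyl]octane-3,5-diol | CCC[C@H](C[C@H](CCc1ccc(OCc2ccccc2)c(OC)c1)O)O
F6 | step 1 | 1-(benzyloxy)-4-(but-3-enyl)-2-methoxybenzene | C=CCCc1ccc(OCc2ccccc2)c(OC)c1
F7 | step 1 | rac-2-{2-[4-(benzyloxy)-3-methoxyphenyl]ethyl}oxirane | C1C(CCc2ccc(OCc3ccccc3)c(OC)c2)O1
F8 | step 1 | (R)-4-[4-(benzyloxy)-3-methoxyphenyl]butane-1,2-diol | OC[C@@H](CCc1ccc(OCc2ccccc2)c(OC)c1)O
F9 | step 2 | (S)-4-[4-(benzyloxy)-3-methoxyphenyl]-1-chlorobutan-2-yl acetate | ClC[C@H](CCc1ccc(OCc2ccccc2)c(OC)c1)OC(C)=O
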